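The numbers belong to no real substance, and the outcome is calculated.

Count your charge in rounds: the starting material is 50.0 charges of free catalyst, so 50% conversion asks, on average, 25.0 rounds per catalyst charged.

starting material 5.0 × 10⁻⁴ M; reagent 1.00 mM; free catalyst 10 µM; added ligand 50 µM

    catalyst intermediate C ⇌ free catalyst + target (K1 = 0.0036 M, k1 = 2.3 s⁻¹)
    starting material + catalyst intermediate B → catalyst intermediate C (k2 = 3300 L mol⁻¹ s⁻¹)
    reagent + free catalyst → catalyst intermediate A (k3 = 1000 L mol⁻¹ s⁻¹)
    free catalyst + added ligand ⇌ idle complex (K4 = 35000 L mol⁻¹, k4 = 390 L mol⁻¹ s⁻¹)
    catalyst intermediate A → by-product + catalyst intermediate B (k5 = 19 s⁻¹)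

* apparent order in free catalyst when 50% of the starting material are converted (percent change of the rate of making target for one percent more free catalyst charged)
* factor on the rate of making target when 50% of the starting material are converted if free catalyst is charged twice over

Within a round the free catalyst stands at a fork. Reagent as charged takes it at 60.0 min⁻¹, added ligand as charged at 1.17 min⁻¹, much slower. Their ratio is 0.0195, the leak per round: captures into the off-cycle idle complex per entry into the round, at the amounts charged.

Counted per round, I reckon that half conversion costs this flask 48.8% of its catalyst in captures, while a flask charged twice over pays 24.4%. But the idle complex lets go at 0.669 min⁻¹. With capture spread evenly over the 1.36 min to half conversion, I keep 65.7% of it, so I put 32.0% idle. For the doubled flask, taken to need half the time, I keep 80.4%, so I put 19.6% idle. If the rate follows the catalyst still in the round, my factor is 2.37, and the order over that doubling is 1.24.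

The forecast, by its own route, gives an order of 1.25 and a factor of 2.36, holding that “Rate is proportional to active catalyst”.

The flask gives an order of 1.2 and a factor of 2.36. At 1.00 min this flask holds target at 40.0% of the starting material charged and 30.3% of its catalyst as idle complex, where the leak on that conversion, with the same release, reckons 28.4%. Capture there is still faster than release, in fractions of the catalyst charged: 0.340 min⁻¹ against 0.203 min⁻¹.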